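## Analysis of the target

Arecatannin A2 (49) is a linear B-type procyanidin tetramer: three (−)-epicatechin units (units 1 to 3, counted from the top) and one terminal (+)-catechin (unit 4) are joined head to tail by three C4–C8 bonds. It is therefore a chain of four 2-aryl-chroman-3-ols. It has eleven stereocentres. In each of units 1 to 3 these are C2, C3 and C4 (2R,3R,4R in units 1 and 2, 2R,3R,4S in unit 3: aryl on C2 and hydroxyl on C3 cis, hydroxyl on C3 and the C4 aryl bond trans); in unit 4 they are C2 and C3 (2R,3S, trans). Within one ring C the centres are contiguous, but neighbouring units communicate only through the hindered C4–C8 bond. Every ring A is a 1,3,5-trioxygenated benzene and every ring B a catechol, so the free compound is sensitive to air and to base (C2 epimerisation through opening of ring C). Each interflavan bond is a doubly benzylic C–C bond to an electron-rich arene and is labile to acid. The difficulty is to make this hindered bond three times with control of the site on ring A (C8, not C6) and of the C4 configuration, and to reach the less stable 2,3-cis arrangement each time; commercial (+)-catechin supplies unit 4 only. The route rests on one feature: ring C of an epicatechin unit (O1, C2, C3, C4, C4a, C8a) is the ring-expanded isomer of a trans-2,3-dihydrobenzofuran in which O1 is bound to the future C3 and the future C2 is an exocyclic benzylic carbon carrying ring B. Moving O1 from C3 to C2 creates the O1–C2 bond, the C3 hydroxyl and both configurations in one stereospecific event, while C4 with its bond to C8 of the next unit is already in place.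

## Retrosynthetic reasoning

Protecting groups. 49 is traced back to 48 by removal of seventeen benzyl ethers (hydrogenolysis, neutral, last) and 48 to 47 by methanolysis of the two ring-B pivalates of unit 1. Benzyl ethers are chosen because one neutral operation frees every phenol and alcohol at the end. The two esters are present only because the key step needs an electron-poor ring B.

Ring C of unit 1 (key disconnection). In 47 the O1–C2 bond of unit 1 is cut and O1 is re-attached to C3 in place of the hydroxyl. This gives the trans-2,3-dihydrobenzofuran mesylate 45, in which the former C2 is an exocyclic benzylic carbon. The cut is made here and not at the C4–C8 bond because it turns the least accessible feature of an epicatechin unit, the cis 2-aryl-3-hydroxy pair, into the outcome of two SN2 inversions. In the forward sense O1 has to displace the mesylate (oxonium ion 46) and the aqueous medium has to open the bridge at the ring carbon. One ring, one skeletal bond and the C2 and C3 configurations result.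

Leaving group and benzylic stereocentre. 45 comes from carbinol 44 by sulfonylation and 44 from ketone 43 by reduction. The forward reduction must give the (S) carbinol, threo to the ring oxygen, because this centre is inverted into C2 (R).

The five-membered ring. 43 is cut at two bonds of the dihydrofuran ring: C2–C3 (the future C3–C4 bond) and O1–C2. This leads to the ortho-quinone methide 42 and the one-carbon partner 14, a sulfonium ylide that already carries ring B. This [4+1] cut builds the ring from an aldehyde-derived carbon and a phenacyl carbon, both easily available. The forward reaction must fix the configuration at the methide carbon (the future C4); for that reason the chirality is placed in the sulfide part of 14. 42 is released from sulfone 41.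

The interflavan bond. 41 is cut at the bond between the future C4 and C8 of the unit below, giving aldehyde 7 and the C8 bromide 38 (used as aryllithium 39). An aryl anion at C8 and an aldehyde make this bond regiospecifically, with no C6/C8 ambiguity and without a C4 cation.

Return to the next lower oligomer. 38 is traced to 37 (bromination at C8 of the top unit), 37 to 36 (benzylation) and 36 to 35 (ester cleavage). The esters cannot survive the organolithium and the C3 hydroxyl must be capped, hence the exchange.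

Iteration. 35 is related to 33 and 26, and 23 to 21 and 4, exactly as 47 is to 45 and 38, with 7 and 14 used each time. The route is thus one five-step sequence (steps 10 to 14) run three times, separated by a three-step adjustment.

Building blocks. 4 comes from (+)-catechin 1 through 2 and 3 (benzylation, C8 bromination). 7 comes from 5 through 6. 14 comes from chloroketone 9 (from 8) and the C2-symmetric sulfide 12, itself made from diol 10 through 11.

## Alternatives that were turned down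

Alternative 1: De novo ring A of unit 3 by recyclisation of a pyranone.
- Disconnection: the C5–C6 bond of ring A of unit 3 in dimer A1. The precursor is the bicyclic 2-pyranone A2, in which ring C with its three stereocentres, the silylated C3 oxygen and the bond from C4 to unit 4 are already present and the future C6 is a methyl group.
- Forward key step: an alkoxide opens the lactone, the methyl ketone enolate so released condenses with the new ester (Claisen condensation), and the diketone aromatises to the 5,7-dihydroxy ring A with O1 already on C8a.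
- For it: recyclisation of 4-oxygenated 6-methyl-2-pyranones to resorcinol-type rings is old and dependable chemistry. On mechanistic security it is stronger than an oxonium shift. It also delivers the two ring-A phenols free and distinct from all benzyl ethers.
- Against it: it creates no stereocentre and no interflavan bond. The whole of ring C, including the hindered C4–C8 bond and the cis-2,3 pair, would have to be built on a non-aromatic pyranone, where the stabilised C4 cation of flavan chemistry is not available. The strongly basic step exposes a C4 methine that is both benzylic and allylic to the pyranone. Each of the three extender units would need its own pyranone synthesis.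
- Comparison: it moves the hard problem upstream instead of solving it. In exchange for its better-precedented key step, the chosen route offers a key step that itself creates ring C and two stereocentres, and a ring A that is bought.

Alternative 2: Late introduction of the three rings B.
- Disconnection: the three C2–C1′ bonds of units 1 to 3 in the perbenzylated tetramer A3, leading to the tris(2-acetoxy) core A5 and three equivalents of the catechol diether A4.
- Forward key step: a Lewis acid ionises the three C2 acetates to oxocarbenium ions and each is arylated by A4 para to an ether oxygen (Friedel–Crafts C-arylation of a cyclic oxocarbenium ion).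
- For it: it is the most convergent of all. One operation would reach the fully protected target, the nucleophile is symmetric and cheap, and no ring-B protecting-group exchange is needed. On step count after the core it beats the chosen route.
- Against it: three stereocentres are set at once by facial attack on planar cations, and the neighbouring C3 benzyloxy group steers the arene trans, toward the 2,3-trans (catechin) series, the opposite of what units 1 to 3 need. The oxygen that must stabilise each cation is an aryl ether oxygen. The same molecule carries four far more nucleophilic rings A with free C6 positions and three acid-labile interflavan bonds under the same Lewis acid. A5, a tetramer without rings B, is reachable by none of the established flavan methods.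
- Comparison: the chosen route replaces facial selectivity on a cation by two stereospecific inversions at sp3 carbon and uses no Lewis acid once an interflavan bond exists.

Alternative 3: Ring A of the catechin terminus by benzannulation.
- Disconnection: the C8–C8a and C6–C7 bonds of ring A of unit 4 in the seco-tetramer A6, leading to the 4-substituted 3-benzyloxycyclobutenone A7 and the trimer siloxyalkyne A8.
- Forward key step: heat opens A7 to a vinylketene, which adds A8 and electrocyclises to the pentasubstituted phenol (Danheiser benzannulation). Ring C of unit 4 is closed afterwards.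
- For it: the last interflavan bond is made without any C6/C8 question, because C8 is an alkyne carbon. A trimer and a monomer are joined convergently under neutral thermal conditions. On regiochemical certainty it is stronger than the electrophilic bromination used in the chosen route.
- Against it: it deals with one of the three interflavan bonds only. A8 still requires the complete epicatechin trimer, ending in a C4 stereocentre that is benzylic and propargylic and must survive prolonged heating. After the annulation, ring C of unit 4 must still be closed by a stereospecific C–O bond formation at C2, with differentiation of two silyl ethers. The catechin unit, the only one that can be bought intact, is the one that is rebuilt.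
- Comparison: the chosen route uses commercial catechin as it is and treats all three interflavan bonds with the same five-step sequence. It pays for this with linearity.

Key step: step 14

The C2-symmetric thiolane is used as the enantiomer whose ylide attacks the required face of the quinone methide; a test reaction shows the sense, and either enantiomer is made from the corresponding hexane-2,5-diol with no other change.

Notation: Bn = benzyl, Piv = pivaloyl, TIPS = triisopropylsilyl, Ms = methanesulfonyl, Tol = 4-methylphenyl. "Cat" is the 3,5,7,3′,4′-penta-O-benzyl-(+)-catechin unit (unit 4). "Epi" is a 3,5,7,3′,4′-penta-O-benzyl-(−)-epicatechin unit joined through C4 (β) to C8 of the unit below. "-8-yl" means attachment through C8 of the top unit. Flavan numbering is used for chromans and benzofuran numbering for dihydrobenzofurans.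

## Route

Step 1
Reactants: 1 (+)-catechin
Product: 2 5,7,3′,4′-tetra-O-benzyl-(+)-catechin
Conditions: BnBr (4.2 equiv), K2CO3, DMF, 0 °C → rt
Reagents that add atoms: benzyl bromide, BrCc1ccccc1
Why: Williamson etherification of the four phenols; carbonate does not deprotonate the C3 alcohol and the phenoxides are capped quickly, so ring C is not opened and C2 keeps its configuration.

Step 2
Reactants: 2 5,7,3′,4′-tetra-O-benzyl-(+)-catechin
Product: 3 3,5,7,3′,4′-penta-O-benzyl-(+)-catechin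
Conditions: NaH, BnBr, DMF, 0 °C → rt
Reagents that add atoms: benzyl bromide, BrCc1ccccc1
Why: Williamson etherification of the secondary alcohol; with every phenol capped no phenoxide can open ring C.

Step 3
Reactants: 3 3,5,7,3′,4′-penta-O-benzyl-(+)-catechin
Product: 4 8-bromo-3,5,7,3′,4′-penta-O-benzyl-(+)-catechin
Conditions: NBS (1.0 equiv), CH2Cl2, −78 °C → rt
Reagents that add atoms: N-bromosuccinimide, O=C1CCC(=O)N1Br
Why: Electrophilic aromatic bromination; in benzylated flavans C8 (between O1 and one benzyloxy group) reacts before C6 (between two benzyloxy groups).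

Step 4
Reactants: 5 2,4,6-trihydroxybenzaldehyde
Product: 6 2,4-bis(benzyloxy)-6-hydroxybenzaldehyde
Conditions: BnBr (2.1 equiv), K2CO3, DMF, 0 °C → rt
Reagents that add atoms: benzyl bromide, BrCc1ccccc1
Why: Williamson etherification that stops at the dibenzyl ether because the last hydroxyl is held in a hydrogen bond to the formyl group; the two ortho hydroxyls are equivalent, so only one product is possible.

Step 5
Reactants: 6 2,4-bis(benzyloxy)-6-hydroxybenzaldehyde
Product: 7 2,4-bis(benzyloxy)-6-(triisopropylsilyloxy)benzaldehyde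
Conditions: NaH, THF/DMF, 0 °C; TIPSCl, 0 °C → rt
Reagents that add atoms: chlorotriisopropylsilane, CC(C)[Si](Cl)(C(C)C)C(C)C
Why: O-silylation of the sodium phenoxide; the bulky silyl ether withstands the aryllithium and resists migration to the alkoxide formed in step 10.

Step 6
Reactants: 8 2-chloro-3′,4′-dihydroxyacetophenone
Product: 9 2-chloro-3′,4′-bis(pivaloyloxy)acetophenone
Conditions: Piv2O (2.4 equiv), Sc(OSO2CF3)3 (cat.), MeCN, rt
Reagents that add atoms: pivalic anhydride, CC(C)(C)C(=O)OC(=O)C(C)(C)C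
Why: Lewis acid-catalysed acylation of both phenols; working without base avoids alkylation of a phenoxide by the chloroketone.

Step 7
Reactants: 10 hexane-2,5-diol (C2-symmetric, one enantiomer)
Product: 11 hexane-2,5-diyl dimethanesulfonate (C2-symmetric)
Conditions: MsCl, Et3N, CH2Cl2, 0 °C
Reagents that add atoms: methanesulfonyl chloride, CS(=O)(=O)Cl
Why: O-sulfonylation of both alcohols; no bond to a stereocentre is broken.

Step 8
Reactants: 11 hexane-2,5-diyl dimethanesulfonate (C2-symmetric)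
Product: 12 trans-2,5-dimethylthiolane
Conditions: Na2S·9H2O, DMSO, rt → 40 °C
Reagents that add atoms: sodium sulfide, [Na+].[Na+].[S-2]
Why: Double SN2 displacement by sulfide (the second one intramolecular, 5-exo-tet); each centre is inverted, so the C2-symmetric dimesylate gives the trans sulfide.

Step 9
Reactants: 9 2-chloro-3′,4′-bis(pivaloyloxy)acetophenone; 12 trans-2,5-dimethylthiolane
Product: 14 2-[3,4-bis(pivaloyloxy)phenyl]-2-oxo-1-(trans-2,5-dimethylthiolan-1-ium-1-yl)ethan-1-ide (stabilised sulfonium ylide), via sulfonium tetrafluoroborate 13 (not isolated)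
Conditions: 12 (1.2 equiv), AgBF4, acetone, rt, dark; filter; then sat. aq K2CO3/CH2Cl2, 0 °C
Reagents that add atoms: none
Why: S-alkylation of the sulfide by the α-chloroketone, driven by precipitation of AgCl, then deprotonation to a carbonyl-stabilised sulfonium ylide, an isolable class of compound. Because the ring is C2-symmetric, sulfur is not a stereocentre and a single ylide results.

Step 10
Reactants: 4 8-bromo-3,5,7,3′,4′-penta-O-benzyl-(+)-catechin; 7 2,4-bis(benzyloxy)-6-(triisopropylsilyloxy)benzaldehyde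
Product: 17 8-{[2,4-bis(benzyloxy)-6-(triisopropylsilyloxy)phenyl](4-methylphenylsulfonyl)methyl}-Cat (epimer mixture at the new carbon), via aryllithium 15 (not isolated), via diarylmethanol 16 (not isolated)
Conditions: n-BuLi, THF, −78 °C; 7, −78 °C; then TolSO2H (3 equiv), CH2Cl2, −78 °C → rt
Reagents that add atoms: 4-methylbenzenesulfinic acid, Cc1ccc(S(=O)O)cc1
Why: Bromine–lithium exchange and 1,2-addition of the C8 aryllithium to the aldehyde make the future C4–C8 bond at a defined ring position. The doubly activated benzhydrol then ionises under the sulfinic acid and is captured at sulfur (SN1 sulfone formation), giving a storable quinone methide precursor. The new carbon is an epimer mixture that step 11 erases.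

Step 11
Reactants: 17 sulfone of step 10; 14 sulfonium ylide
Product: 19 (2S,3R)-4,6-bis(benzyloxy)-2-[3,4-bis(pivaloyloxy)benzoyl]-3-(Cat-8-yl)-2,3-dihydrobenzofuran, via ortho-quinone methide 18 (not isolated)
Conditions: 14 (1.5 equiv, the enantiomer that furnishes the 2S,3R ketone), TBAF (1.1 equiv), THF/CH2Cl2, −40 °C → rt
Reagents that add atoms: none
Why: Fluoride removes the silyl group and the phenoxide expels sulfinate (1,4-elimination) to ortho-quinone methide 18, which undergoes the sulfonium ylide [4+1] annulation: conjugate addition of 14 to the methide carbon, then 5-exo-tet SN2 closure by the phenoxide with loss of the sulfide. C3 (the future C4) is set by the C2-symmetric sulfonium group, which exposes one face of the ylide carbon and so selects the face of the methide (reagent control); C2 becomes trans through the anti betaine and, being α to the ketone, by equilibration. Any minor isomer is a diastereomer because unit 4 is chiral, and should be removable by chromatography.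

Step 12
Reactants: 19 trans-2-aroyl-2,3-dihydrobenzofuran
Product: 20 (S)-[3,4-bis(pivaloyloxy)phenyl][(2S,3R)-4,6-bis(benzyloxy)-3-(Cat-8-yl)-2,3-dihydrobenzofuran-2-yl]methanol
Conditions: (S)-1-methyl-3,3-diphenyltetrahydro-1H,3H-pyrrolo[1,2-c][1,3,2]oxazaborole (the (S)-CBS catalyst, 0.2 equiv), BH3·SMe2, THF, −20 °C
Reagents that add atoms: none
Why: Corey–Bakshi–Shibata reduction: with the aryl ring as the large group the (S) catalyst should give the (S) carbinol. The Felkin–Anh preference of this α-aryloxy ketone (C–O1 bond anti to the incoming hydride, approach past H) leads to the same threo alcohol, a matched case. Borane at −20 °C leaves aryl pivalates and benzyl ethers alone.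

Step 13
Reactants: 20 (S)-carbinol
Product: 21 (S)-[3,4-bis(pivaloyloxy)phenyl][(2S,3R)-4,6-bis(benzyloxy)-3-(Cat-8-yl)-2,3-dihydrobenzofuran-2-yl]methyl methanesulfonate
Conditions: Ms2O, Et3N, CH2Cl2, −20 °C → 0 °C; used without delay
Reagents that add atoms: methanesulfonic anhydride, CS(=O)(=O)OS(C)(=O)=O
Why: O-sulfonylation with retention at carbon. The anhydride keeps chloride out, and the ester-bearing ring B together with the β-oxygen keeps the benzylic mesylate from ionising during isolation.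

Step 14
Reactants: 21 benzylic mesylate
Product: 23 [5,7-di-O-benzyl-3′,4′-di-O-pivaloyl-(−)-epicatechin]-(4β→8)-Cat (free C3 hydroxyl on unit 3), via bridged oxonium ion 22 (not isolated)
Conditions: (CF3)2CHOH/H2O (4:1), NaHCO3 (2 equiv), 40 °C
Reagents that add atoms: water, O
Why: Proposed new method: in the ionising but weakly nucleophilic medium the ring oxygen O1 displaces the mesylate from the exocyclic benzylic carbon from the rear (3-exo-tet, inversion) to give bridged oxonium ion 22, and water then attacks the former ring carbon anti to O1 (second inversion), so that the O1–C3 bond is exchanged for O1–C2 and the C3 hydroxyl appears; the closest known reaction type is the ring expansion of 2-(1-sulfonyloxyalkyl) cyclic ethers through bicyclic oxonium ions and the interconversion of 2-(halomethyl)-2,3-dihydrobenzofurans with 3-substituted chromans, not yet shown for a stereodefined benzylic carbon with an aryl ether oxygen as the migrating group. Ring C is therefore closed not by a direct 6-endo attack but by the 3-exo-tet closure followed by cleavage of the O1–C3 bond that the three- and five-membered rings share. C2 (R) is fixed by the (S) carbinol carbon through SN2 inversion, C3 (R) by inversion of the (2S) ring carbon, and C4 (R) is carried over untouched, so the threo, trans mesylate can only give the 2,3-cis-3,4-trans chroman. The step needs participation by O1 to outrun plain solvolysis and needs water to open the bridge at C3 and not at C2. The two pivaloyloxy groups on ring B and the β-oxygen withhold a free benzylic cation, which would lose configuration or suffer a hydride shift to an oxocarbenium ion; attack of water at C2 only returns carbinol 20 with net retention, which is mesylated again, so material drains toward 23. The electron-rich aryl group on C4 is held about 120° away from the breaking O1–C3 bond and cannot migrate, its trans position keeps its ortho oxygens from the benzylic carbon, and NaHCO3 protects the acid-labile C4–C8 bond.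

Step 15
Reactants: 23 dimer dipivalate
Product: 24 [5,7-di-O-benzyl-(−)-epicatechin]-(4β→8)-Cat (free 3-, 3′- and 4′-hydroxyls on unit 3)
Conditions: K2CO3 (0.5 equiv), MeOH/THF, rt, argon
Reagents that add atoms: none
Why: Base-catalysed transesterification (methanolysis) of the two aryl pivalates; short exposure at room temperature with exclusion of oxygen avoids catecholate oxidation and opening of ring C.

Step 16
Reactants: 24 dimer triol
Product: 25 Epi-(4β→8)-Cat (deca-O-benzyl dimer)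
Conditions: BnBr, K2CO3, DMF, rt; then NaH, 0 °C → rt (one pot)
Reagents that add atoms: benzyl bromide, BrCc1ccccc1
Why: Williamson etherification in two stages: the catechol is capped under carbonate before the stronger base is added for the C3 alcohol, so no free phenoxide meets NaH. The esters, which the organolithium of the next cycle would not tolerate, are thereby replaced.

Step 17
Reactants: 25 Epi-(4β→8)-Cat
Product: 26 8-bromo-Epi-(4β→8)-Cat (bromine on C8 of unit 3)
Conditions: NBS (1.0 equiv), CH2Cl2, −78 °C → −20 °C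
Reagents that add atoms: N-bromosuccinimide, O=C1CCC(=O)N1Br
Why: Electrophilic aromatic bromination: the only position of the reactive C8 type (between O1 and one benzyloxy group) is that of unit 3. The other free positions, C6 of units 3 and 4, are of the slower, doubly flanked type.

Step 18
Reactants: 26 8-bromo-Epi-(4β→8)-Cat; 7 2,4-bis(benzyloxy)-6-(triisopropylsilyloxy)benzaldehyde
Product: 29 8-{[2,4-bis(benzyloxy)-6-(triisopropylsilyloxy)phenyl](4-methylphenylsulfonyl)methyl}-Epi-(4β→8)-Cat (substituent on C8 of unit 3; epimer mixture at the new carbon), via aryllithium 27 (not isolated), via diarylmethanol 28 (not isolated)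
Conditions: n-BuLi, THF, −78 °C; 7, −78 °C; then TolSO2H (3 equiv), CH2Cl2, −78 °C → rt
Reagents that add atoms: 4-methylbenzenesulfinic acid, Cc1ccc(S(=O)O)cc1
Why: Bromine–lithium exchange, 1,2-addition to the aldehyde and SN1 sulfone formation as in step 10; only benzyl ethers are present, which tolerate the organolithium at −78 °C.

Step 19
Reactants: 29 sulfone of step 18; 14 sulfonium ylide
Product: 31 (2S,3R)-4,6-bis(benzyloxy)-2-[3,4-bis(pivaloyloxy)benzoyl]-3-{[Epi-(4β→8)-Cat]-8-yl}-2,3-dihydrobenzofuran, via ortho-quinone methide 30 (not isolated)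
Conditions: 14 (1.5 equiv, the enantiomer that furnishes the 2S,3R ketone), TBAF (1.1 equiv), THF/CH2Cl2, −40 °C → rt
Reagents that add atoms: none
Why: Fluoride-triggered 1,4-elimination to the ortho-quinone methide and sulfonium ylide [4+1] annulation as in step 11; the chiral sulfonium group sets C3 (future C4 of unit 2) and the trans C2 follows.

Step 20
Reactants: 31 trans-2-aroyl-2,3-dihydrobenzofuran
Product: 32 (S)-[3,4-bis(pivaloyloxy)phenyl][(2S,3R)-4,6-bis(benzyloxy)-3-{[Epi-(4β→8)-Cat]-8-yl}-2,3-dihydrobenzofuran-2-yl]methanol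
Conditions: (S)-1-methyl-3,3-diphenyltetrahydro-1H,3H-pyrrolo[1,2-c][1,3,2]oxazaborole (the (S)-CBS catalyst, 0.2 equiv), BH3·SMe2, THF, −20 °C
Reagents that add atoms: none
Why: Corey–Bakshi–Shibata reduction, matched with the Felkin–Anh preference of the α-aryloxy ketone as in step 12, gives the (S), threo carbinol.

Step 21
Reactants: 32 (S)-carbinol
Product: 33 methanesulfonate of 32 (S at the benzylic carbon)
Conditions: Ms2O, Et3N, CH2Cl2, −20 °C → 0 °C; used without delay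
Reagents that add atoms: methanesulfonic anhydride, CS(=O)(=O)OS(C)(=O)=O
Why: O-sulfonylation with retention, as in step 13.

Step 22
Reactants: 33 benzylic mesylate
Product: 35 [5,7-di-O-benzyl-3′,4′-di-O-pivaloyl-(−)-epicatechin]-(4β→8)-Epi-(4β→8)-Cat (free C3 hydroxyl on unit 2), via bridged oxonium ion 34 (not isolated)
Conditions: (CF3)2CHOH/H2O (4:1), NaHCO3 (2 equiv), 40 °C
Reagents that add atoms: water, O
Why: Proposed new method: the same O1 participation as in step 14 (3-exo-tet closure to oxonium ion 34 with inversion at the benzylic carbon, then opening by water at the ring carbon with a second inversion) builds ring C of unit 2; the closest known reaction type is the oxonium-mediated ring expansion of 2-(1-sulfonyloxyalkyl) cyclic ethers. C2 and C3 of unit 2 are set by the two inversions and C4 is carried over. The benzyl ethers and the interflavan bond below are inert to the buffered medium.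

Step 23
Reactants: 35 trimer dipivalate
Product: 36 [5,7-di-O-benzyl-(−)-epicatechin]-(4β→8)-Epi-(4β→8)-Cat (free 3-, 3′- and 4′-hydroxyls on unit 2)
Conditions: K2CO3 (0.5 equiv), MeOH/THF, rt, argon
Reagents that add atoms: none
Why: Methanolysis (transesterification) of the two aryl pivalates as in step 15.

Step 24
Reactants: 36 trimer triol
Product: 37 Epi-(4β→8)-Epi-(4β→8)-Cat (pentadeca-O-benzyl trimer)
Conditions: BnBr, K2CO3, DMF, rt; then NaH, 0 °C → rt (one pot)
Reagents that add atoms: benzyl bromide, BrCc1ccccc1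
Why: Two-stage Williamson etherification as in step 16.

Step 25
Reactants: 37 perbenzylated trimer
Product: 38 8-bromo-Epi-(4β→8)-Epi-(4β→8)-Cat (bromine on C8 of unit 2)
Conditions: NBS (1.0 equiv), CH2Cl2, −78 °C → −20 °C
Reagents that add atoms: N-bromosuccinimide, O=C1CCC(=O)N1Br
Why: Electrophilic aromatic bromination at the only C8-type position, that of unit 2, as in step 17.

Step 26
Reactants: 38 8-bromo trimer; 7 2,4-bis(benzyloxy)-6-(triisopropylsilyloxy)benzaldehyde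
Product: 41 8-{[2,4-bis(benzyloxy)-6-(triisopropylsilyloxy)phenyl](4-methylphenylsulfonyl)methyl}-Epi-(4β→8)-Epi-(4β→8)-Cat (substituent on C8 of unit 2; epimer mixture at the new carbon), via aryllithium 39 (not isolated), via diarylmethanol 40 (not isolated)
Conditions: n-BuLi, THF, −78 °C; 7, −78 °C; then TolSO2H (3 equiv), CH2Cl2, −78 °C → rt
Reagents that add atoms: 4-methylbenzenesulfinic acid, Cc1ccc(S(=O)O)cc1
Why: Bromine–lithium exchange, 1,2-addition to the aldehyde and SN1 sulfone formation as in step 10.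

Step 27
Reactants: 41 sulfone of step 26; 14 sulfonium ylide
Product: 43 (2S,3R)-4,6-bis(benzyloxy)-2-[3,4-bis(pivaloyloxy)benzoyl]-3-{[Epi-(4β→8)-Epi-(4β→8)-Cat]-8-yl}-2,3-dihydrobenzofuran, via ortho-quinone methide 42 (not isolated)
Conditions: 14 (1.5 equiv, the enantiomer that furnishes the 2S,3R ketone), TBAF (1.1 equiv), THF/CH2Cl2, −40 °C → rt
Reagents that add atoms: none
Why: Fluoride-triggered 1,4-elimination and sulfonium ylide [4+1] annulation as in step 11; the chiral sulfonium group sets C3 (future C4 of unit 1) and the trans C2 follows.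

Step 28
Reactants: 43 trans-2-aroyl-2,3-dihydrobenzofuran
Product: 44 (S)-[3,4-bis(pivaloyloxy)phenyl][(2S,3R)-4,6-bis(benzyloxy)-3-{[Epi-(4β→8)-Epi-(4β→8)-Cat]-8-yl}-2,3-dihydrobenzofuran-2-yl]methanol
Conditions: (S)-1-methyl-3,3-diphenyltetrahydro-1H,3H-pyrrolo[1,2-c][1,3,2]oxazaborole (the (S)-CBS catalyst, 0.2 equiv), BH3·SMe2, THF, −20 °C
Reagents that add atoms: none
Why: Corey–Bakshi–Shibata reduction, matched with the Felkin–Anh preference as in step 12, gives the (S), threo carbinol.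

Step 29
Reactants: 44 (S)-carbinol
Product: 45 methanesulfonate of 44 (S at the benzylic carbon)
Conditions: Ms2O, Et3N, CH2Cl2, −20 °C → 0 °C; used without delay
Reagents that add atoms: methanesulfonic anhydride, CS(=O)(=O)OS(C)(=O)=O
Why: O-sulfonylation with retention, as in step 13.

Step 30
Reactants: 45 benzylic mesylate
Product: 47 [5,7-di-O-benzyl-3′,4′-di-O-pivaloyl-(−)-epicatechin]-(4β→8)-Epi-(4β→8)-Epi-(4β→8)-Cat (free C3 hydroxyl on unit 1), via bridged oxonium ion 46 (not isolated)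
Conditions: (CF3)2CHOH/H2O (4:1), NaHCO3 (2 equiv), 40 °C
Reagents that add atoms: water, O
Why: Proposed new method: O1 participation as in step 14 (3-exo-tet closure to oxonium ion 46 with inversion at the benzylic carbon, then opening by water at the ring carbon with a second inversion) builds ring C of unit 1; the closest known reaction type is the oxonium-mediated ring expansion of 2-(1-sulfonyloxyalkyl) cyclic ethers. C2 and C3 of unit 1 are set by the two inversions and C4 is carried over; the buffered medium spares the two interflavan bonds already present.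

Step 31
Reactants: 47 tetramer dipivalate
Product: 48 [5,7-di-O-benzyl-(−)-epicatechin]-(4β→8)-Epi-(4β→8)-Epi-(4β→8)-Cat (free 3-, 3′- and 4′-hydroxyls on unit 1)
Conditions: K2CO3 (0.5 equiv), MeOH/THF, rt, argon
Reagents that add atoms: none
Why: Methanolysis (transesterification) of the two aryl pivalates; it is done before the hydrogenolysis so that base never meets the free polyphenol.

Step 32
Reactants: 48 heptadeca-O-benzyl tetramer
Product: 49 arecatannin A2
Conditions: H2 (1 atm), Pd(OH)2/C, THF/MeOH/H2O, rt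
Reagents that add atoms: none
Why: Hydrogenolysis of seventeen benzyl ethers under neutral conditions; the C4–C8 bonds and the benzylic C2–O1 bonds of flavans are expected to survive this catalyst at atmospheric pressure, and no stereocentre is touched.

## Compound list

1 | (+)-catechin | Oc1cc(O)c2c(c1)O[C@H](c1ccc(O)c(O)c1)[C@@H](O)C2 | starting material
2 | 5,7,3′,4′-tetra-O-benzyl-(+)-catechin | c1c(OCc3ccccc3)cc(OCc3ccccc3)c2c1O[C@H](c1ccc(OCc3ccccc3)c(OCc3ccccc3)c1)[C@@H](O)C2 | intermediate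
3 | 3,5,7,3′,4′-penta-O-benzyl-(+)-catechin | c1c(OCc3ccccc3)cc(OCc3ccccc3)c2c1O[C@H](c1ccc(OCc3ccccc3)c(OCc3ccccc3)c1)[C@@H](OCc3ccccc3)C2 | intermediate
4 | 8-bromo-3,5,7,3′,4′-penta-O-benzyl-(+)-catechin | Brc1c(OCc3ccccc3)cc(OCc3ccccc3)c2c1O[C@H](c1ccc(OCc3ccccc3)c(OCc3ccccc3)c1)[C@@H](OCc3ccccc3)C2 | intermediate
5 | 2,4,6-trihydroxybenzaldehyde | O=Cc1c(O)cc(O)cc1O | starting material
6 | 2,4-bis(benzyloxy)-6-hydroxybenzaldehyde | O=Cc1c(O)cc(OCc2ccccc2)cc1OCc1ccccc1 | intermediate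
7 | 2,4-bis(benzyloxy)-6-(triisopropylsilyloxy)benzaldehyde | O=Cc1c(O[Si](C(C)C)(C(C)C)C(C)C)cc(OCc2ccccc2)cc1OCc1ccccc1 | intermediate
8 | 2-chloro-3′,4′-dihydroxyacetophenone | O=C(CCl)c1ccc(O)c(O)c1 | starting material
9 | 2-chloro-3′,4′-bis(pivaloyloxy)acetophenone | O=C(CCl)c1ccc(OC(=O)C(C)(C)C)c(OC(=O)C(C)(C)C)c1 | intermediate
10 | hexane-2,5-diol (C2-symmetric, one enantiomer; 10 to 14 are drawn without their configuration) | CC(O)CCC(C)O | starting material
11 | hexane-2,5-diyl dimethanesulfonate (C2-symmetric) | CC(OS(C)(=O)=O)CCC(C)OS(C)(=O)=O | intermediate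
12 | trans-2,5-dimethylthiolane | CC1CCC(C)S1 | intermediate
13 | trans-1-{2-[3,4-bis(pivaloyloxy)phenyl]-2-oxoethyl}-2,5-dimethylthiolan-1-ium tetrafluoroborate | CC1CCC(C)[S+]1CC(=O)c1ccc(OC(=O)C(C)(C)C)c(OC(=O)C(C)(C)C)c1.F[B-](F)(F)F | intermediate
14 | 2-[3,4-bis(pivaloyloxy)phenyl]-2-oxo-1-(trans-2,5-dimethylthiolan-1-ium-1-yl)ethan-1-ide (sulfonium ylide) | CC1CCC(C)[S+]1[CH-]C(=O)c1ccc(OC(=O)C(C)(C)C)c(OC(=O)C(C)(C)C)c1 | intermediate
15 | 8-lithio-3,5,7,3′,4′-penta-O-benzyl-(+)-catechin | [Li]c1c(OCc3ccccc3)cc(OCc3ccccc3)c2c1O[C@H](c1ccc(OCc3ccccc3)c(OCc3ccccc3)c1)[C@@H](OCc3ccccc3)C2 | intermediate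
16 | [2,4-bis(benzyloxy)-6-(triisopropylsilyloxy)phenyl](Cat-8-yl)methanol, both epimers at the carbinol carbon | CC(C)[Si](C(C)C)(C(C)C)Oc1cc(OCc3ccccc3)cc(OCc3ccccc3)c1C(O)c1c(OCc3ccccc3)cc(OCc3ccccc3)c2c1O[C@H](c1ccc(OCc3ccccc3)c(OCc3ccccc3)c1)[C@@H](OCc3ccccc3)C2 | intermediate
17 | 8-{[2,4-bis(benzyloxy)-6-(triisopropylsilyloxy)phenyl](4-methylphenylsulfonyl)methyl}-Cat, both epimers at the sulfonyl-bearing carbon | CC(C)[Si](C(C)C)(C(C)C)Oc1cc(OCc3ccccc3)cc(OCc3ccccc3)c1C(S(=O)(=O)c1ccc(C)cc1)c1c(OCc3ccccc3)cc(OCc3ccccc3)c2c1O[C@H](c1ccc(OCc3ccccc3)c(OCc3ccccc3)c1)[C@@H](OCc3ccccc3)C2 | intermediate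
18 | 3,5-bis(benzyloxy)-6-[(Cat-8-yl)methylidene]cyclohexa-2,4-dien-1-one (ortho-quinone methide) | O=C1C=C(OCc3ccccc3)C=C(OCc3ccccc3)C1=Cc1c(OCc3ccccc3)cc(OCc3ccccc3)c2c1O[C@H](c1ccc(OCc3ccccc3)c(OCc3ccccc3)c1)[C@@H](OCc3ccccc3)C2 | intermediate
19 | (2S,3R)-4,6-bis(benzyloxy)-2-[3,4-bis(pivaloyloxy)benzoyl]-3-(Cat-8-yl)-2,3-dihydrobenzofuran | c1c(OCc3ccccc3)cc(OCc3ccccc3)c2c1O[C@H](C(=O)c1ccc(OC(=O)C(C)(C)C)c(OC(=O)C(C)(C)C)c1)[C@H]2c1c(OCc3ccccc3)cc(OCc3ccccc3)c2c1O[C@H](c1ccc(OCc3ccccc3)c(OCc3ccccc3)c1)[C@@H](OCc3ccccc3)C2 | intermediate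
20 | (S)-[3,4-bis(pivaloyloxy)phenyl][(2S,3R)-4,6-bis(benzyloxy)-3-(Cat-8-yl)-2,3-dihydrobenzofuran-2-yl]methanol | c1c(OCc3ccccc3)cc(OCc3ccccc3)c2c1O[C@H]([C@@H](O)c1ccc(OC(=O)C(C)(C)C)c(OC(=O)C(C)(C)C)c1)[C@H]2c1c(OCc3ccccc3)cc(OCc3ccccc3)c2c1O[C@H](c1ccc(OCc3ccccc3)c(OCc3ccccc3)c1)[C@@H](OCc3ccccc3)C2 | intermediate
21 | methanesulfonate of 20 (S at the benzylic carbon) | c1c(OCc3ccccc3)cc(OCc3ccccc3)c2c1O[C@H]([C@@H](OS(C)(=O)=O)c1ccc(OC(=O)C(C)(C)C)c(OC(=O)C(C)(C)C)c1)[C@H]2c1c(OCc3ccccc3)cc(OCc3ccccc3)c2c1O[C@H](c1ccc(OCc3ccccc3)c(OCc3ccccc3)c1)[C@@H](OCc3ccccc3)C2 | intermediate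
22 | bridged oxonium methanesulfonate from 21: O1 bonded to C8a, to the inverted benzylic carbon (future C2) and to the ring carbon (future C3) | c1c(OCc3ccccc3)cc(OCc3ccccc3)c2c1[O+]4[C@H]([C@H]4c1ccc(OC(=O)C(C)(C)C)c(OC(=O)C(C)(C)C)c1)[C@H]2c1c(OCc3ccccc3)cc(OCc3ccccc3)c2c1O[C@H](c1ccc(OCc3ccccc3)c(OCc3ccccc3)c1)[C@@H](OCc3ccccc3)C2.CS(=O)(=O)[O-] | intermediate
23 | [5,7-di-O-benzyl-3′,4′-di-O-pivaloyl-(−)-epicatechin]-(4β→8)-Cat | c1c(OCc3ccccc3)cc(OCc3ccccc3)c2c1O[C@H](c1ccc(OC(=O)C(C)(C)C)c(OC(=O)C(C)(C)C)c1)[C@H](O)[C@H]2c1c(OCc3ccccc3)cc(OCc3ccccc3)c2c1O[C@H](c1ccc(OCc3ccccc3)c(OCc3ccccc3)c1)[C@@H](OCc3ccccc3)C2 | intermediate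
24 | [5,7-di-O-benzyl-(−)-epicatechin]-(4β→8)-Cat | c1c(OCc3ccccc3)cc(OCc3ccccc3)c2c1O[C@H](c1ccc(O)c(O)c1)[C@H](O)[C@H]2c1c(OCc3ccccc3)cc(OCc3ccccc3)c2c1O[C@H](c1ccc(OCc3ccccc3)c(OCc3ccccc3)c1)[C@@H](OCc3ccccc3)C2 | intermediate
25 | Epi-(4β→8)-Cat | c1c(OCc3ccccc3)cc(OCc3ccccc3)c2c1O[C@H](c1ccc(OCc3ccccc3)c(OCc3ccccc3)c1)[C@H](OCc3ccccc3)[C@H]2c1c(OCc3ccccc3)cc(OCc3ccccc3)c2c1O[C@H](c1ccc(OCc3ccccc3)c(OCc3ccccc3)c1)[C@@H](OCc3ccccc3)C2 | intermediate
26 | 8-bromo-Epi-(4β→8)-Cat | Brc1c(OCc3ccccc3)cc(OCc3ccccc3)c2c1O[C@H](c1ccc(OCc3ccccc3)c(OCc3ccccc3)c1)[C@H](OCc3ccccc3)[C@H]2c1c(OCc3ccccc3)cc(OCc3ccccc3)c2c1O[C@H](c1ccc(OCc3ccccc3)c(OCc3ccccc3)c1)[C@@H](OCc3ccccc3)C2 | intermediate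
27 | 8-lithio-Epi-(4β→8)-Cat | [Li]c1c(OCc3ccccc3)cc(OCc3ccccc3)c2c1O[C@H](c1ccc(OCc3ccccc3)c(OCc3ccccc3)c1)[C@H](OCc3ccccc3)[C@H]2c1c(OCc3ccccc3)cc(OCc3ccccc3)c2c1O[C@H](c1ccc(OCc3ccccc3)c(OCc3ccccc3)c1)[C@@H](OCc3ccccc3)C2 | intermediate
28 | [2,4-bis(benzyloxy)-6-(triisopropylsilyloxy)phenyl]{[Epi-(4β→8)-Cat]-8-yl}methanol, both epimers at the carbinol carbon | CC(C)[Si](C(C)C)(C(C)C)Oc1cc(OCc3ccccc3)cc(OCc3ccccc3)c1C(O)c1c(OCc3ccccc3)cc(OCc3ccccc3)c2c1O[C@H](c1ccc(OCc3ccccc3)c(OCc3ccccc3)c1)[C@H](OCc3ccccc3)[C@H]2c1c(OCc3ccccc3)cc(OCc3ccccc3)c2c1O[C@H](c1ccc(OCc3ccccc3)c(OCc3ccccc3)c1)[C@@H](OCc3ccccc3)C2 | intermediate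
29 | 8-{[2,4-bis(benzyloxy)-6-(triisopropylsilyloxy)phenyl](4-methylphenylsulfonyl)methyl}-Epi-(4β→8)-Cat, both epimers at the sulfonyl-bearing carbon | CC(C)[Si](C(C)C)(C(C)C)Oc1cc(OCc3ccccc3)cc(OCc3ccccc3)c1C(S(=O)(=O)c1ccc(C)cc1)c1c(OCc3ccccc3)cc(OCc3ccccc3)c2c1O[C@H](c1ccc(OCc3ccccc3)c(OCc3ccccc3)c1)[C@H](OCc3ccccc3)[C@H]2c1c(OCc3ccccc3)cc(OCc3ccccc3)c2c1O[C@H](c1ccc(OCc3ccccc3)c(OCc3ccccc3)c1)[C@@H](OCc3ccccc3)C2 | intermediate
30 | 3,5-bis(benzyloxy)-6-({[Epi-(4β→8)-Cat]-8-yl}methylidene)cyclohexa-2,4-dien-1-one (ortho-quinone methide) | O=C1C=C(OCc3ccccc3)C=C(OCc3ccccc3)C1=Cc1c(OCc3ccccc3)cc(OCc3ccccc3)c2c1O[C@H](c1ccc(OCc3ccccc3)c(OCc3ccccc3)c1)[C@H](OCc3ccccc3)[C@H]2c1c(OCc3ccccc3)cc(OCc3ccccc3)c2c1O[C@H](c1ccc(OCc3ccccc3)c(OCc3ccccc3)c1)[C@@H](OCc3ccccc3)C2 | intermediate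
31 | (2S,3R)-4,6-bis(benzyloxy)-2-[3,4-bis(pivaloyloxy)benzoyl]-3-{[Epi-(4β→8)-Cat]-8-yl}-2,3-dihydrobenzofuran | c1c(OCc3ccccc3)cc(OCc3ccccc3)c2c1O[C@H](C(=O)c1ccc(OC(=O)C(C)(C)C)c(OC(=O)C(C)(C)C)c1)[C@H]2c1c(OCc3ccccc3)cc(OCc3ccccc3)c2c1O[C@H](c1ccc(OCc3ccccc3)c(OCc3ccccc3)c1)[C@H](OCc3ccccc3)[C@H]2c1c(OCc3ccccc3)cc(OCc3ccccc3)c2c1O[C@H](c1ccc(OCc3ccccc3)c(OCc3ccccc3)c1)[C@@H](OCc3ccccc3)C2 | intermediate
32 | (S)-[3,4-bis(pivaloyloxy)phenyl][(2S,3R)-4,6-bis(benzyloxy)-3-{[Epi-(4β→8)-Cat]-8-yl}-2,3-dihydrobenzofuran-2-yl]methanol | c1c(OCc3ccccc3)cc(OCc3ccccc3)c2c1O[C@H]([C@@H](O)c1ccc(OC(=O)C(C)(C)C)c(OC(=O)C(C)(C)C)c1)[C@H]2c1c(OCc3ccccc3)cc(OCc3ccccc3)c2c1O[C@H](c1ccc(OCc3ccccc3)c(OCc3ccccc3)c1)[C@H](OCc3ccccc3)[C@H]2c1c(OCc3ccccc3)cc(OCc3ccccc3)c2c1O[C@H](c1ccc(OCc3ccccc3)c(OCc3ccccc3)c1)[C@@H](OCc3ccccc3)C2 | intermediate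
33 | methanesulfonate of 32 (S at the benzylic carbon) | c1c(OCc3ccccc3)cc(OCc3ccccc3)c2c1O[C@H]([C@@H](OS(C)(=O)=O)c1ccc(OC(=O)C(C)(C)C)c(OC(=O)C(C)(C)C)c1)[C@H]2c1c(OCc3ccccc3)cc(OCc3ccccc3)c2c1O[C@H](c1ccc(OCc3ccccc3)c(OCc3ccccc3)c1)[C@H](OCc3ccccc3)[C@H]2c1c(OCc3ccccc3)cc(OCc3ccccc3)c2c1O[C@H](c1ccc(OCc3ccccc3)c(OCc3ccccc3)c1)[C@@H](OCc3ccccc3)C2 | intermediate
34 | bridged oxonium methanesulfonate from 33 (O1 bonded to C8a, to the inverted benzylic carbon and to the ring carbon) | c1c(OCc3ccccc3)cc(OCc3ccccc3)c2c1[O+]4[C@H]([C@H]4c1ccc(OC(=O)C(C)(C)C)c(OC(=O)C(C)(C)C)c1)[C@H]2c1c(OCc3ccccc3)cc(OCc3ccccc3)c2c1O[C@H](c1ccc(OCc3ccccc3)c(OCc3ccccc3)c1)[C@H](OCc3ccccc3)[C@H]2c1c(OCc3ccccc3)cc(OCc3ccccc3)c2c1O[C@H](c1ccc(OCc3ccccc3)c(OCc3ccccc3)c1)[C@@H](OCc3ccccc3)C2.CS(=O)(=O)[O-] | intermediate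
35 | [5,7-di-O-benzyl-3′,4′-di-O-pivaloyl-(−)-epicatechin]-(4β→8)-Epi-(4β→8)-Cat | c1c(OCc3ccccc3)cc(OCc3ccccc3)c2c1O[C@H](c1ccc(OC(=O)C(C)(C)C)c(OC(=O)C(C)(C)C)c1)[C@H](O)[C@H]2c1c(OCc3ccccc3)cc(OCc3ccccc3)c2c1O[C@H](c1ccc(OCc3ccccc3)c(OCc3ccccc3)c1)[C@H](OCc3ccccc3)[C@H]2c1c(OCc3ccccc3)cc(OCc3ccccc3)c2c1O[C@H](c1ccc(OCc3ccccc3)c(OCc3ccccc3)c1)[C@@H](OCc3ccccc3)C2 | intermediate
36 | [5,7-di-O-benzyl-(−)-epicatechin]-(4β→8)-Epi-(4β→8)-Cat | c1c(OCc3ccccc3)cc(OCc3ccccc3)c2c1O[C@H](c1ccc(O)c(O)c1)[C@H](O)[C@H]2c1c(OCc3ccccc3)cc(OCc3ccccc3)c2c1O[C@H](c1ccc(OCc3ccccc3)c(OCc3ccccc3)c1)[C@H](OCc3ccccc3)[C@H]2c1c(OCc3ccccc3)cc(OCc3ccccc3)c2c1O[C@H](c1ccc(OCc3ccccc3)c(OCc3ccccc3)c1)[C@@H](OCc3ccccc3)C2 | intermediate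
37 | Epi-(4β→8)-Epi-(4β→8)-Cat | c1c(OCc3ccccc3)cc(OCc3ccccc3)c2c1O[C@H](c1ccc(OCc3ccccc3)c(OCc3ccccc3)c1)[C@H](OCc3ccccc3)[C@H]2c1c(OCc3ccccc3)cc(OCc3ccccc3)c2c1O[C@H](c1ccc(OCc3ccccc3)c(OCc3ccccc3)c1)[C@H](OCc3ccccc3)[C@H]2c1c(OCc3ccccc3)cc(OCc3ccccc3)c2c1O[C@H](c1ccc(OCc3ccccc3)c(OCc3ccccc3)c1)[C@@H](OCc3ccccc3)C2 | intermediate
38 | 8-bromo-Epi-(4β→8)-Epi-(4β→8)-Cat | Brc1c(OCc3ccccc3)cc(OCc3ccccc3)c2c1O[C@H](c1ccc(OCc3ccccc3)c(OCc3ccccc3)c1)[C@H](OCc3ccccc3)[C@H]2c1c(OCc3ccccc3)cc(OCc3ccccc3)c2c1O[C@H](c1ccc(OCc3ccccc3)c(OCc3ccccc3)c1)[C@H](OCc3ccccc3)[C@H]2c1c(OCc3ccccc3)cc(OCc3ccccc3)c2c1O[C@H](c1ccc(OCc3ccccc3)c(OCc3ccccc3)c1)[C@@H](OCc3ccccc3)C2 | intermediate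
39 | 8-lithio-Epi-(4β→8)-Epi-(4β→8)-Cat | [Li]c1c(OCc3ccccc3)cc(OCc3ccccc3)c2c1O[C@H](c1ccc(OCc3ccccc3)c(OCc3ccccc3)c1)[C@H](OCc3ccccc3)[C@H]2c1c(OCc3ccccc3)cc(OCc3ccccc3)c2c1O[C@H](c1ccc(OCc3ccccc3)c(OCc3ccccc3)c1)[C@H](OCc3ccccc3)[C@H]2c1c(OCc3ccccc3)cc(OCc3ccccc3)c2c1O[C@H](c1ccc(OCc3ccccc3)c(OCc3ccccc3)c1)[C@@H](OCc3ccccc3)C2 | intermediate
40 | [2,4-bis(benzyloxy)-6-(triisopropylsilyloxy)phenyl]{[Epi-(4β→8)-Epi-(4β→8)-Cat]-8-yl}methanol, both epimers at the carbinol carbon | CC(C)[Si](C(C)C)(C(C)C)Oc1cc(OCc3ccccc3)cc(OCc3ccccc3)c1C(O)c1c(OCc3ccccc3)cc(OCc3ccccc3)c2c1O[C@H](c1ccc(OCc3ccccc3)c(OCc3ccccc3)c1)[C@H](OCc3ccccc3)[C@H]2c1c(OCc3ccccc3)cc(OCc3ccccc3)c2c1O[C@H](c1ccc(OCc3ccccc3)c(OCc3ccccc3)c1)[C@H](OCc3ccccc3)[C@H]2c1c(OCc3ccccc3)cc(OCc3ccccc3)c2c1O[C@H](c1ccc(OCc3ccccc3)c(OCc3ccccc3)c1)[C@@H](OCc3ccccc3)C2 | intermediate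
41 | 8-{[2,4-bis(benzyloxy)-6-(triisopropylsilyloxy)phenyl](4-methylphenylsulfonyl)methyl}-Epi-(4β→8)-Epi-(4β→8)-Cat, both epimers at the sulfonyl-bearing carbon | CC(C)[Si](C(C)C)(C(C)C)Oc1cc(OCc3ccccc3)cc(OCc3ccccc3)c1C(S(=O)(=O)c1ccc(C)cc1)c1c(OCc3ccccc3)cc(OCc3ccccc3)c2c1O[C@H](c1ccc(OCc3ccccc3)c(OCc3ccccc3)c1)[C@H](OCc3ccccc3)[C@H]2c1c(OCc3ccccc3)cc(OCc3ccccc3)c2c1O[C@H](c1ccc(OCc3ccccc3)c(OCc3ccccc3)c1)[C@H](OCc3ccccc3)[C@H]2c1c(OCc3ccccc3)cc(OCc3ccccc3)c2c1O[C@H](c1ccc(OCc3ccccc3)c(OCc3ccccc3)c1)[C@@H](OCc3ccccc3)C2 | intermediate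
42 | 3,5-bis(benzyloxy)-6-({[Epi-(4β→8)-Epi-(4β→8)-Cat]-8-yl}methylidene)cyclohexa-2,4-dien-1-one (ortho-quinone methide) | O=C1C=C(OCc3ccccc3)C=C(OCc3ccccc3)C1=Cc1c(OCc3ccccc3)cc(OCc3ccccc3)c2c1O[C@H](c1ccc(OCc3ccccc3)c(OCc3ccccc3)c1)[C@H](OCc3ccccc3)[C@H]2c1c(OCc3ccccc3)cc(OCc3ccccc3)c2c1O[C@H](c1ccc(OCc3ccccc3)c(OCc3ccccc3)c1)[C@H](OCc3ccccc3)[C@H]2c1c(OCc3ccccc3)cc(OCc3ccccc3)c2c1O[C@H](c1ccc(OCc3ccccc3)c(OCc3ccccc3)c1)[C@@H](OCc3ccccc3)C2 | intermediate
43 | (2S,3R)-4,6-bis(benzyloxy)-2-[3,4-bis(pivaloyloxy)benzoyl]-3-{[Epi-(4β→8)-Epi-(4β→8)-Cat]-8-yl}-2,3-dihydrobenzofuran | c1c(OCc3ccccc3)cc(OCc3ccccc3)c2c1O[C@H](C(=O)c1ccc(OC(=O)C(C)(C)C)c(OC(=O)C(C)(C)C)c1)[C@H]2c1c(OCc3ccccc3)cc(OCc3ccccc3)c2c1O[C@H](c1ccc(OCc3ccccc3)c(OCc3ccccc3)c1)[C@H](OCc3ccccc3)[C@H]2c1c(OCc3ccccc3)cc(OCc3ccccc3)c2c1O[C@H](c1ccc(OCc3ccccc3)c(OCc3ccccc3)c1)[C@H](OCc3ccccc3)[C@H]2c1c(OCc3ccccc3)cc(OCc3ccccc3)c2c1O[C@H](c1ccc(OCc3ccccc3)c(OCc3ccccc3)c1)[C@@H](OCc3ccccc3)C2 | intermediate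
44 | (S)-[3,4-bis(pivaloyloxy)phenyl][(2S,3R)-4,6-bis(benzyloxy)-3-{[Epi-(4β→8)-Epi-(4β→8)-Cat]-8-yl}-2,3-dihydrobenzofuran-2-yl]methanol | c1c(OCc3ccccc3)cc(OCc3ccccc3)c2c1O[C@H]([C@@H](O)c1ccc(OC(=O)C(C)(C)C)c(OC(=O)C(C)(C)C)c1)[C@H]2c1c(OCc3ccccc3)cc(OCc3ccccc3)c2c1O[C@H](c1ccc(OCc3ccccc3)c(OCc3ccccc3)c1)[C@H](OCc3ccccc3)[C@H]2c1c(OCc3ccccc3)cc(OCc3ccccc3)c2c1O[C@H](c1ccc(OCc3ccccc3)c(OCc3ccccc3)c1)[C@H](OCc3ccccc3)[C@H]2c1c(OCc3ccccc3)cc(OCc3ccccc3)c2c1O[C@H](c1ccc(OCc3ccccc3)c(OCc3ccccc3)c1)[C@@H](OCc3ccccc3)C2 | intermediate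
45 | methanesulfonate of 44 (S at the benzylic carbon) | c1c(OCc3ccccc3)cc(OCc3ccccc3)c2c1O[C@H]([C@@H](OS(C)(=O)=O)c1ccc(OC(=O)C(C)(C)C)c(OC(=O)C(C)(C)C)c1)[C@H]2c1c(OCc3ccccc3)cc(OCc3ccccc3)c2c1O[C@H](c1ccc(OCc3ccccc3)c(OCc3ccccc3)c1)[C@H](OCc3ccccc3)[C@H]2c1c(OCc3ccccc3)cc(OCc3ccccc3)c2c1O[C@H](c1ccc(OCc3ccccc3)c(OCc3ccccc3)c1)[C@H](OCc3ccccc3)[C@H]2c1c(OCc3ccccc3)cc(OCc3ccccc3)c2c1O[C@H](c1ccc(OCc3ccccc3)c(OCc3ccccc3)c1)[C@@H](OCc3ccccc3)C2 | intermediate
46 | bridged oxonium methanesulfonate from 45 (O1 bonded to C8a, to the inverted benzylic carbon and to the ring carbon) | c1c(OCc3ccccc3)cc(OCc3ccccc3)c2c1[O+]4[C@H]([C@H]4c1ccc(OC(=O)C(C)(C)C)c(OC(=O)C(C)(C)C)c1)[C@H]2c1c(OCc3ccccc3)cc(OCc3ccccc3)c2c1O[C@H](c1ccc(OCc3ccccc3)c(OCc3ccccc3)c1)[C@H](OCc3ccccc3)[C@H]2c1c(OCc3ccccc3)cc(OCc3ccccc3)c2c1O[C@H](c1ccc(OCc3ccccc3)c(OCc3ccccc3)c1)[C@H](OCc3ccccc3)[C@H]2c1c(OCc3ccccc3)cc(OCc3ccccc3)c2c1O[C@H](c1ccc(OCc3ccccc3)c(OCc3ccccc3)c1)[C@@H](OCc3ccccc3)C2.CS(=O)(=O)[O-] | intermediate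
47 | [5,7-di-O-benzyl-3′,4′-di-O-pivaloyl-(−)-epicatechin]-(4β→8)-Epi-(4β→8)-Epi-(4β→8)-Cat | c1c(OCc3ccccc3)cc(OCc3ccccc3)c2c1O[C@H](c1ccc(OC(=O)C(C)(C)C)c(OC(=O)C(C)(C)C)c1)[C@H](O)[C@H]2c1c(OCc3ccccc3)cc(OCc3ccccc3)c2c1O[C@H](c1ccc(OCc3ccccc3)c(OCc3ccccc3)c1)[C@H](OCc3ccccc3)[C@H]2c1c(OCc3ccccc3)cc(OCc3ccccc3)c2c1O[C@H](c1ccc(OCc3ccccc3)c(OCc3ccccc3)c1)[C@H](OCc3ccccc3)[C@H]2c1c(OCc3ccccc3)cc(OCc3ccccc3)c2c1O[C@H](c1ccc(OCc3ccccc3)c(OCc3ccccc3)c1)[C@@H](OCc3ccccc3)C2 | intermediate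
48 | [5,7-di-O-benzyl-(−)-epicatechin]-(4β→8)-Epi-(4β→8)-Epi-(4β→8)-Cat | c1c(OCc3ccccc3)cc(OCc3ccccc3)c2c1O[C@H](c1ccc(O)c(O)c1)[C@H](O)[C@H]2c1c(OCc3ccccc3)cc(OCc3ccccc3)c2c1O[C@H](c1ccc(OCc3ccccc3)c(OCc3ccccc3)c1)[C@H](OCc3ccccc3)[C@H]2c1c(OCc3ccccc3)cc(OCc3ccccc3)c2c1O[C@H](c1ccc(OCc3ccccc3)c(OCc3ccccc3)c1)[C@H](OCc3ccccc3)[C@H]2c1c(OCc3ccccc3)cc(OCc3ccccc3)c2c1O[C@H](c1ccc(OCc3ccccc3)c(OCc3ccccc3)c1)[C@@H](OCc3ccccc3)C2 | intermediate
49 | arecatannin A2, (−)-epicatechin-(4β→8)-(−)-epicatechin-(4β→8)-(−)-epicatechin-(4β→8)-(+)-catechin | Oc1cc(O)c2c(c1)O[C@H](c1ccc(O)c(O)c1)[C@H](O)[C@H]2c1c(O)cc(O)c2c1O[C@H](c1ccc(O)c(O)c1)[C@H](O)[C@H]2c1c(O)cc(O)c2c1O[C@H](c1ccc(O)c(O)c1)[C@H](O)[C@H]2c1c(O)cc(O)c2c1O[C@H](c1ccc(O)c(O)c1)[C@@H](O)C2 | target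

## Step count and least certain steps

Total number of steps: 32. Longest linear sequence: 26 steps (steps 1 to 3 and 10 to 32, from (+)-catechin 1).

Step 14 (key step; carries the label "Proposed new method:"). The most likely failure is ionisation without participation by O1: direct displacement of the mesylate by water or solvent, or a 1,2-hydride shift after loss of the leaving group. Either would erase the C2 configuration or break the skeleton, because an aryl ether oxygen is a weak neighbouring group and a three-membered oxonium ring is strained. The second failure is opening of the bridge at the benzylic carbon, which only returns carbinol 20. The fallback uses known chemistry, sets out from 2 and returns to the route at 25. Dess–Martin periodinane oxidises the C3 alcohol of 2 to (2R)-5,7-bis(benzyloxy)-2-[3,4-bis(benzyloxy)phenyl]chroman-3-one F1. LiBH(s-Bu)3 in THF at −78 °C reduces F1 from the face opposite the C2 aryl group to 5,7,3′,4′-tetra-O-benzyl-(−)-epicatechin F2. DDQ with 2-ethoxyethanol in CH2Cl2 oxidises C4 of F2 to 4β-(2-ethoxyethoxy)-5,7,3′,4′-tetra-O-benzyl-(−)-epicatechin F3. Me3SiOSO2CF3 in CH2Cl2 at −78 °C ionises F3 to the C4 cation, which alkylates C8 of an excess of 2 anti to the C3 hydroxyl and gives [5,7,3′,4′-tetra-O-benzylepicatechin]-(4β→8)-[5,7,3′,4′-tetra-O-benzylcatechin] F4. NaH and BnBr in DMF then benzylate both C3 hydroxyls of F4 to give 25.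

Step 30 (carries the same label; the largest and most valuable substrate). The most likely failure is slow participation, because the heptadeca-benzylated mesylate is crowded and poorly solvated in the aqueous fluoro-alcohol, so that elimination or plain solvolysis competes. The fallback uses known chemistry, sets out from 37 and returns at 49. F3 (made as above) is added slowly to 37 and Me3SiOSO2CF3 in CH2Cl2 at −78 °C; the C4 cation alkylates C8 of the top unit of 37 and gives [5,7,3′,4′-tetra-O-benzylepicatechin]-(4β→8)-Epi-(4β→8)-Epi-(4β→8)-Cat F5. Hydrogenolysis of F5 over Pd(OH)2/C gives 49 directly. Step 22 carries the same label and the same risk on the trimer; it is covered by the coupling route given below for step 17, which also ends at 37.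

Step 11 (and its repeats 19 and 27). The most likely failure is poor facial selectivity at the methide carbon, because the chiral ylide may be mismatched with the chiral, hindered quinone methide; this would give the wrong C4 configuration. The fallback abandons reagent control, sets out from 9 and returns at 19. Chloroketone 9 is alkylated onto tetrahydrothiophene with AgBF4 to give 1-{2-[3,4-bis(pivaloyloxy)phenyl]-2-oxoethyl}thiolan-1-ium tetrafluoroborate F6, and aqueous K2CO3 converts F6 into the achiral ylide 2-[3,4-bis(pivaloyloxy)phenyl]-2-oxo-1-(thiolan-1-ium-1-yl)ethan-1-ide F7. F7 is combined with 17 and TBAF as in step 11. It gives the two trans annulation products, 19 and its (2R,3S) isomer F8; they are diastereomers because of unit 4 and are separated by chromatography.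

Step 17 (and its repeat 25). The most likely failure is loss of site selectivity: bromination at C6 of the lower unit or double bromination, because all free ring-A positions are strongly activated. The fallback needs no aryl bromide, sets out from 25 and returns at 37. F3 (made as above) and 25 are treated with Me3SiOSO2CF3 in CH2Cl2 at −78 °C; the C4 cation alkylates C8 of unit 3 and gives [5,7,3′,4′-tetra-O-benzylepicatechin]-(4β→8)-Epi-(4β→8)-Cat F9. NaH and BnBr then benzylate its C3 hydroxyl to give 37, bypassing 26 to 36.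

## Further compounds

F1 | step 14 | (2R)-5,7-bis(benzyloxy)-2-[3,4-bis(benzyloxy)phenyl]chroman-3-one | c1c(OCc3ccccc3)cc(OCc3ccccc3)c2c1O[C@H](c1ccc(OCc3ccccc3)c(OCc3ccccc3)c1)C(=O)C2
F2 | step 14 | 5,7,3′,4′-tetra-O-benzyl-(−)-epicatechin | c1c(OCc3ccccc3)cc(OCc3ccccc3)c2c1O[C@H](c1ccc(OCc3ccccc3)c(OCc3ccccc3)c1)[C@H](O)C2
F3 | step 14 | 4β-(2-ethoxyethoxy)-5,7,3′,4′-tetra-O-benzyl-(−)-epicatechin | c1c(OCc3ccccc3)cc(OCc3ccccc3)c2c1O[C@H](c1ccc(OCc3ccccc3)c(OCc3ccccc3)c1)[C@H](O)[C@H]2OCCOCC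
F4 | step 14 | [5,7,3′,4′-tetra-O-benzylepicatechin]-(4β→8)-[5,7,3′,4′-tetra-O-benzylcatechin] | c1c(OCc3ccccc3)cc(OCc3ccccc3)c2c1O[C@H](c1ccc(OCc3ccccc3)c(OCc3ccccc3)c1)[C@H](O)[C@H]2c1c(OCc3ccccc3)cc(OCc3ccccc3)c2c1O[C@H](c1ccc(OCc3ccccc3)c(OCc3ccccc3)c1)[C@@H](O)C2
F5 | step 30 | [5,7,3′,4′-tetra-O-benzylepicatechin]-(4β→8)-Epi-(4β→8)-Epi-(4β→8)-Cat | c1c(OCc3ccccc3)cc(OCc3ccccc3)c2c1O[C@H](c1ccc(OCc3ccccc3)c(OCc3ccccc3)c1)[C@H](O)[C@H]2c1c(OCc3ccccc3)cc(OCc3ccccc3)c2c1O[C@H](c1ccc(OCc3ccccc3)c(OCc3ccccc3)c1)[C@H](OCc3ccccc3)[C@H]2c1c(OCc3ccccc3)cc(OCc3ccccc3)c2c1O[C@H](c1ccc(OCc3ccccc3)c(OCc3ccccc3)c1)[C@H](OCc3ccccc3)[C@H]2c1c(OCc3ccccc3)cc(OCc3ccccc3)c2c1O[C@H](c1ccc(OCc3ccccc3)c(OCc3ccccc3)c1)[C@@H](OCc3ccccc3)C2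
F6 | step 11 | 1-{2-[3,4-bis(pivaloyloxy)phenyl]-2-oxoethyl}thiolan-1-ium tetrafluoroborate | O=C(C[S+]1CCCC1)c1ccc(OC(=O)C(C)(C)C)c(OC(=O)C(C)(C)C)c1.F[B-](F)(F)F
F7 | step 11 | 2-[3,4-bis(pivaloyloxy)phenyl]-2-oxo-1-(thiolan-1-ium-1-yl)ethan-1-ide | O=C([CH-][S+]1CCCC1)c1ccc(OC(=O)C(C)(C)C)c(OC(=O)C(C)(C)C)c1
F8 | step 11 | (2R,3S)-4,6-bis(benzyloxy)-2-[3,4-bis(pivaloyloxy)benzoyl]-3-(Cat-8-yl)-2,3-dihydrobenzofuran | c1c(OCc3ccccc3)cc(OCc3ccccc3)c2c1O[C@@H](C(=O)c1ccc(OC(=O)C(C)(C)C)c(OC(=O)C(C)(C)C)c1)[C@@H]2c1c(OCc3ccccc3)cc(OCc3ccccc3)c2c1O[C@H](c1ccc(OCc3ccccc3)c(OCc3ccccc3)c1)[C@@H](OCc3ccccc3)C2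
F9 | step 17 | [5,7,3′,4′-tetra-O-benzylepicatechin]-(4β→8)-Epi-(4β→8)-Cat | c1c(OCc3ccccc3)cc(OCc3ccccc3)c2c1O[C@H](c1ccc(OCc3ccccc3)c(OCc3ccccc3)c1)[C@H](O)[C@H]2c1c(OCc3ccccc3)cc(OCc3ccccc3)c2c1O[C@H](c1ccc(OCc3ccccc3)c(OCc3ccccc3)c1)[C@H](OCc3ccccc3)[C@H]2c1c(OCc3ccccc3)cc(OCc3ccccc3)c2c1O[C@H](c1ccc(OCc3ccccc3)c(OCc3ccccc3)c1)[C@@H](OCc3ccccc3)C2
A1 | alternative 1 | [5,7-dihydroxy-3-O-(tert-butyldimethylsilyl)-3′,4′-di-O-benzylepicatechin]-(4β→8)-[penta-O-benzylcatechin] | Oc1cc(O)c2c(c1)O[C@H](c1ccc(OCc3ccccc3)c(OCc3ccccc3)c1)[C@H](O[Si](C)(C)C(C)(C)C)[C@H]2c1c(OCc3ccccc3)cc(OCc3ccccc3)c2c1O[C@H](c1ccc(OCc3ccccc3)c(OCc3ccccc3)c1)[C@@H](OCc3ccccc3)C2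
A2 | alternative 1 | 2-[3,4-bis(benzyloxy)phenyl]-3-(tert-butyldimethylsilyloxy)-7-methyl-4-(penta-O-benzylcatechin-8-yl)-3,4-dihydro-2H,5H-pyrano[4,3-b]pyran-5-one, ring C configured as in unit 3 | CC4=CC(O[C@H](c1ccc(OCc3ccccc3)c(OCc3ccccc3)c1)[C@H](O[Si](C)(C)C(C)(C)C)[C@H]5c1c(OCc3ccccc3)cc(OCc3ccccc3)c2c1O[C@H](c1ccc(OCc3ccccc3)c(OCc3ccccc3)c1)[C@@H](OCc3ccccc3)C2)=C5C(=O)O4
A3 | alternative 2 | per-O-benzyl arecatannin A2 (all twenty hydroxyls as benzyl ethers) | c3ccccc3COc1cc(OCc3ccccc3)c2c(c1)O[C@H](c1ccc(OCc3ccccc3)c(OCc3ccccc3)c1)[C@H](OCc3ccccc3)[C@H]2c1c(OCc3ccccc3)cc(OCc3ccccc3)c2c1O[C@H](c1ccc(OCc3ccccc3)c(OCc3ccccc3)c1)[C@H](OCc3ccccc3)[C@H]2c1c(OCc3ccccc3)cc(OCc3ccccc3)c2c1O[C@H](c1ccc(OCc3ccccc3)c(OCc3ccccc3)c1)[C@H](OCc3ccccc3)[C@H]2c1c(OCc3ccccc3)cc(OCc3ccccc3)c2c1O[C@H](c1ccc(OCc3ccccc3)c(OCc3ccccc3)c1)[C@@H](OCc3ccccc3)C2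
A4 | alternative 2 | 1,2-bis(benzyloxy)benzene | C(Oc1ccccc1OCc1ccccc1)c1ccccc1
A5 | alternative 2 | tetramer core with an acetoxy group in place of ring B on C2 of units 1 to 3 (anomeric mixtures), otherwise benzylated as A3 | c3ccccc3COc1cc(OCc3ccccc3)c2c(c1)OC(OC(C)=O)[C@H](OCc3ccccc3)[C@H]2c1c(OCc3ccccc3)cc(OCc3ccccc3)c2c1OC(OC(C)=O)[C@H](OCc3ccccc3)[C@H]2c1c(OCc3ccccc3)cc(OCc3ccccc3)c2c1OC(OC(C)=O)[C@H](OCc3ccccc3)[C@H]2c1c(OCc3ccccc3)cc(OCc3ccccc3)c2c1O[C@H](c1ccc(OCc3ccccc3)c(OCc3ccccc3)c1)[C@@H](OCc3ccccc3)C2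
A6 | alternative 3 | seco-tetramer: ring A of unit 4 formed (free C8a hydroxyl, C7 triisopropylsilyl ether), ring C of unit 4 open | c3ccccc3COc1cc(OCc3ccccc3)c2c(c1)O[C@H](c1ccc(OCc3ccccc3)c(OCc3ccccc3)c1)[C@H](OCc3ccccc3)[C@H]2c1c(OCc3ccccc3)cc(OCc3ccccc3)c2c1O[C@H](c1ccc(OCc3ccccc3)c(OCc3ccccc3)c1)[C@H](OCc3ccccc3)[C@H]2c1c(OCc3ccccc3)cc(OCc3ccccc3)c2c1O[C@H](c1ccc(OCc3ccccc3)c(OCc3ccccc3)c1)[C@H](OCc3ccccc3)[C@H]2c1c(O[Si](C(C)C)(C(C)C)C(C)C)cc(OCc3ccccc3)c(C[C@H](OCc3ccccc3)[C@@H](O[Si](CC)(CC)CC)c2ccc(OCc3ccccc3)c(OCc3ccccc3)c2)c1O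
A7 | alternative 3 | 3-(benzyloxy)-4-{(2S,3S)-type side chain: 2-(benzyloxy)-3-[3,4-bis(benzyloxy)phenyl]-3-(triethylsilyloxy)propyl}cyclobut-2-en-1-one, side chain configured as in A6 | O=C1C=C(OCc3ccccc3)C1C[C@H](OCc3ccccc3)[C@@H](O[Si](CC)(CC)CC)c2ccc(OCc3ccccc3)c(OCc3ccccc3)c2
A8 | alternative 3 | Epi-(4β→8)-Epi-(4β→8)-[penta-O-benzylepicatechin] carrying a (triisopropylsilyloxy)ethynyl group on C4 (β) of the lowest unit | c1c(OCc3ccccc3)cc(OCc3ccccc3)c2c1O[C@H](c1ccc(OCc3ccccc3)c(OCc3ccccc3)c1)[C@H](OCc3ccccc3)[C@H]2c1c(OCc3ccccc3)cc(OCc3ccccc3)c2c1O[C@H](c1ccc(OCc3ccccc3)c(OCc3ccccc3)c1)[C@H](OCc3ccccc3)[C@H]2c1c(OCc3ccccc3)cc(OCc3ccccc3)c2c1O[C@H](c1ccc(OCc3ccccc3)c(OCc3ccccc3)c1)[C@H](OCc3ccccc3)[C@H]2C#CO[Si](C(C)C)(C(C)C)C(C)C
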